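**Plan**
1. Retrosynthesis: C4 is taken back to a ketone, and the pyran ring is then cut at C2–C3 and O1–C8a. This gives ethyl formate (the C2–O1 unit) and the 2-fluorodeoxybenzoin 10. Compound 10 is cut at C3–C1' into ring A acetophenone 7 and ring B bromide 9, and the C6 prenyl bond goes back by a Claisen shift to an aryl 1,1-dimethylallyl ether of acetylated 5-fluororesorcinol.
2. Enabling feature: ring A is 5,7-dioxygenated, so C8a lies meta to O5 and O7 and ortho to C4. With a temporary C4=O, a fluoride at C8a is open to addition–elimination and C3–H2 is acidic. The free 7-OH para to C4 later lets the C4 oxygen leave through a para-quinone methide.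
3. Forward order: ring A is dressed first (acetyl, C6 prenyl, O7-MOM, O5-Me), ring B is joined at C3 by ketone α-arylation, and the pyranone ring closes in one pot (step 8). The C2=C3 bond is then reduced and the MOM groups are removed.
4. Stereochemistry: C3 is the only stereocentre. It is set in the last step by ruthenium-catalysed asymmetric transfer hydrogenation with dynamic kinetic resolution of the racemic isoflavanone ((R,R)-TsDPEN ligand), followed in the same pot by loss of the C4 oxygen.

Key step: step 8

Assumption: 5-fluororesorcinol (1), carbonate 3 and bromophenol 8 are taken as catalogue compounds, and ethyl formate (11) as a bulk chemical.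

**Route**

Step 1
Reactants: 1 5-fluorobenzene-1,3-diol (5-fluororesorcinol)
Product: 2 1-(2-fluoro-4,6-dihydroxyphenyl)ethan-1-one
Conditions: AcOH, BF3·OEt2, 90 °C
Reagents that add atoms: acetic acid, CC(=O)O
Why: Friedel–Crafts (Nencki-type) C-acylation of a resorcinol, in which the electrophile should enter para to one OH and ortho to the other (between OH and F) as in the resorcinol-to-resacetophenone case, the ketone product being deactivated toward a second acylation.

Step 2
Reactants: 2 1-(2-fluoro-4,6-dihydroxyphenyl)ethan-1-one; 3 tert-butyl 2-methylbut-3-en-2-yl carbonate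
Product: 4 1-[2-fluoro-6-hydroxy-4-(2-methylbut-3-en-2-yloxy)phenyl]ethan-1-one
Conditions: Pd(PPh3)4 (2 mol %), THF, 0 °C to rt
Reagents that add atoms: none
Why: Tsuji–Trost O-allylation, in which the 1,1-dimethyl-π-allylpalladium complex formed from 3 with loss of CO2 should be attacked at its tertiary terminus by the free 4-OH while the 6-OH stays locked in its hydrogen bond to the acetyl group.

Step 3
Reactants: 4 1-[2-fluoro-6-hydroxy-4-(2-methylbut-3-en-2-yloxy)phenyl]ethan-1-one
Product: 5 1-[6-fluoro-2,4-dihydroxy-3-(3-methylbut-2-en-1-yl)phenyl]ethan-1-one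
Conditions: PhNEt2, 160 °C
Reagents that add atoms: none
Why: Aromatic Claisen rearrangement ([3,3]) of the aryl 1,1-dimethylallyl ether, which delivers a normal prenyl group to an ortho carbon; the hydrogen-bonded 2-hydroxyacetophenone unit fixes the ring double bond so that migration should go to the carbon between the two oxygens (future C6 of the chroman) and not to the carbon next to fluorine.

Step 4
Reactants: 5 1-[6-fluoro-2,4-dihydroxy-3-(3-methylbut-2-en-1-yl)phenyl]ethan-1-one
Product: 6 1-[6-fluoro-2-hydroxy-4-(methoxymethoxy)-3-(3-methylbut-2-en-1-yl)phenyl]ethan-1-one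
Conditions: MOMCl (1.1 equiv), K2CO3, acetone, rt
Reagents that add atoms: chloromethyl methyl ether, COCCl
Why: Williamson-type O-alkylation of the more acidic, non-chelated phenol para to the acetyl group, the ortho OH being held in the intramolecular hydrogen bond and reacting much more slowly.

Step 5
Reactants: 6 1-[6-fluoro-2-hydroxy-4-(methoxymethoxy)-3-(3-methylbut-2-en-1-yl)phenyl]ethan-1-one
Product: 7 1-[6-fluoro-2-methoxy-4-(methoxymethoxy)-3-(3-methylbut-2-en-1-yl)phenyl]ethan-1-one
Conditions: MeI, K2CO3, DMF, 50 °C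
Reagents that add atoms: iodomethane, CI
Why: Williamson O-methylation of the remaining hydrogen-bonded phenol under more forcing conditions, which is possible now that it is the only acidic OH in the molecule.

Step 6
Reactants: 8 4-bromo-3-methoxyphenol
Product: 9 1-bromo-2-methoxy-4-(methoxymethoxy)benzene
Conditions: MOMCl, K2CO3, acetone, rt
Reagents that add atoms: chloromethyl methyl ether, COCCl
Why: Williamson-type MOM protection of the phenol, giving an acetal that is stable to the later palladium, enolate and hydride steps.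

Step 7
Reactants: 7 1-[6-fluoro-2-methoxy-4-(methoxymethoxy)-3-(3-methylbut-2-en-1-yl)phenyl]ethan-1-one; 9 1-bromo-2-methoxy-4-(methoxymethoxy)benzene
Product: 10 1-[6-fluoro-2-methoxy-4-(methoxymethoxy)-3-(3-methylbut-2-en-1-yl)phenyl]-2-[2-methoxy-4-(methoxymethoxy)phenyl]ethan-1-one
Conditions: Pd2(dba)3 (2 mol %), XPhos (5 mol %), NaOtBu, toluene, 80 °C
Reagents that add atoms: none
Why: Palladium-catalysed α-arylation of a methyl ketone enolate (Buchwald–Hartwig type), in which oxidative addition of 9, enolate binding and C–C reductive elimination from the bulky biarylphosphine complex should give the mono-arylated deoxybenzoin, the ortho-methoxy group of 9 hindering a second arylation and the C–F bond being inert to zerovalent palladium.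

Step 8
Reactants: 10 1-[6-fluoro-2-methoxy-4-(methoxymethoxy)-3-(3-methylbut-2-en-1-yl)phenyl]-2-[2-methoxy-4-(methoxymethoxy)phenyl]ethan-1-one; 11 ethyl formate
Product: 13 5-methoxy-3-[2-methoxy-4-(methoxymethoxy)phenyl]-7-(methoxymethoxy)-6-(3-methylbut-2-en-1-yl)-4H-chromen-4-one, via sodium formyl enolate 12 (not isolated)
Conditions: NaH (1.2 equiv), THF, 0 °C to rt; then concentrate, DMF, 100 °C
Reagents that add atoms: none
Why: The sodium enolate of 10 should undergo Claisen C-formylation by ethyl formate at C3 (C2–C3 bond) to give the chelated hydroxymethylene-ketone enolate 12, whose formyl oxygen then adds to C8a and expels fluoride through a Meisenheimer intermediate stabilised by the ortho C4 carbonyl (O1–C8a bond). The closest known reaction types are the ethyl formate isoflavone synthesis and the SNAr closure of 1-(2-fluoroaryl)-1,3-dicarbonyl enolates to chromones and flavones. The pyranone ring closes by a six-membered addition–elimination at the sp2 carbon C8a (6-exo-trig with respect to the C8a=C8 bond of the Meisenheimer intermediate) and is driven by formation of the aromatic 4H-chromen-4-one. No stereocentre is formed. The step needs O- rather than C-arylation and closure at one defined carbon: only the formyl oxygen can reach an aryl carbon through a six-membered transition state, C8a carries the only fluoride, and C8a lies meta to both ring A oxygens so that their donation does not reach the attacked carbon. Using about one equivalent of NaH leaves ethanol rather than ethoxide in the pot, which should keep intermolecular displacement of fluoride down.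

Step 9
Reactants: 13 5-methoxy-3-[2-methoxy-4-(methoxymethoxy)phenyl]-7-(methoxymethoxy)-6-(3-methylbut-2-en-1-yl)-4H-chromen-4-one
Product: 14 rac-5-methoxy-3-[2-methoxy-4-(methoxymethoxy)phenyl]-7-(methoxymethoxy)-6-(3-methylbut-2-en-1-yl)-2,3-dihydro-4H-chromen-4-one
Conditions: LiBH(sec-Bu)3 (L-Selectride, 1.1 equiv), THF, −78 °C; then H2O
Reagents that add atoms: none
Why: Conjugate (1,4) hydride addition of the bulky trialkylborohydride to C2 of the chromone followed by protonation at C3, a known isoflavone-to-isoflavanone reduction that leaves the prenyl alkene alone and gives C3 as a racemate on purpose because it is set in step 11.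

Step 10
Reactants: 14 rac-5-methoxy-3-[2-methoxy-4-(methoxymethoxy)phenyl]-7-(methoxymethoxy)-6-(3-methylbut-2-en-1-yl)-2,3-dihydro-4H-chromen-4-one
Product: 15 rac-7-hydroxy-3-(4-hydroxy-2-methoxyphenyl)-5-methoxy-6-(3-methylbut-2-en-1-yl)-2,3-dihydro-4H-chromen-4-one
Conditions: 3 M HCl, MeOH, 40 °C
Reagents that add atoms: none
Why: Acid-catalysed acetal exchange should remove both MOM groups, and it is placed at the ketone stage because the freed 7-OH is then a vinylogous acid and a poor nucleophile toward the neighbouring prenyl alkene.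

Step 11
Reactants: 15 rac-7-hydroxy-3-(4-hydroxy-2-methoxyphenyl)-5-methoxy-6-(3-methylbut-2-en-1-yl)-2,3-dihydro-4H-chromen-4-one
Product: 18 (3R)-3-(4-hydroxy-2-methoxyphenyl)-5-methoxy-6-(3-methylbut-2-en-1-yl)-3,4-dihydro-2H-chromen-7-ol, via cis-isoflavan-4-ol 16 (not isolated), via para-quinone methide 17 (not isolated)
Conditions: RuCl(p-cymene)[(R,R)-TsDPEN] (3 mol %), HCO2H/Et3N (5:2), EtOAc, 40 °C
Reagents that add atoms: none
Why: Noyori–Ikariya asymmetric transfer hydrogenation with dynamic kinetic resolution, in which C3 of 15 epimerises through the enol under Et3N and the (R,R)-catalyst should reduce the (3R)-ketone from the face anti to the C3 aryl group to give the cis-(3R,4R)-alcohol 16 (C3 set by catalyst control), after which 16 ionises to the para-quinone methide 17 because the free 7-OH is para to C4, and ruthenium hydride adds to C4 without touching C3.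

**Compound list**
1 | 5-fluorobenzene-1,3-diol (5-fluororesorcinol) | Oc1cc(O)cc(F)c1 | starting material
2 | 1-(2-fluoro-4,6-dihydroxyphenyl)ethan-1-one | CC(=O)c1c(O)cc(O)cc1F | intermediate
3 | tert-butyl 2-methylbut-3-en-2-yl carbonate | C=CC(C)(C)OC(=O)OC(C)(C)C | starting material
4 | 1-[2-fluoro-6-hydroxy-4-(2-methylbut-3-en-2-yloxy)phenyl]ethan-1-one | CC(=O)c1c(O)cc(OC(C)(C)C=C)cc1F | intermediate
5 | 1-[6-fluoro-2,4-dihydroxy-3-(3-methylbut-2-en-1-yl)phenyl]ethan-1-one | CC(=O)c1c(O)c(CC=C(C)C)c(O)cc1F | intermediate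
6 | 1-[6-fluoro-2-hydroxy-4-(methoxymethoxy)-3-(3-methylbut-2-en-1-yl)phenyl]ethan-1-one | CC(=O)c1c(O)c(CC=C(C)C)c(OCOC)cc1F | intermediate
7 | 1-[6-fluoro-2-methoxy-4-(methoxymethoxy)-3-(3-methylbut-2-en-1-yl)phenyl]ethan-1-one | CC(=O)c1c(OC)c(CC=C(C)C)c(OCOC)cc1F | intermediate
8 | 4-bromo-3-methoxyphenol | COc1cc(O)ccc1Br | starting material
9 | 1-bromo-2-methoxy-4-(methoxymethoxy)benzene | COCOc1ccc(Br)c(OC)c1 | intermediate
10 | 1-[6-fluoro-2-methoxy-4-(methoxymethoxy)-3-(3-methylbut-2-en-1-yl)phenyl]-2-[2-methoxy-4-(methoxymethoxy)phenyl]ethan-1-one | COCOc1ccc(CC(=O)c2c(OC)c(CC=C(C)C)c(OCOC)cc2F)c(OC)c1 | intermediate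
11 | ethyl formate | CCOC=O | starting material
12 | sodium (Z)-3-[6-fluoro-2-methoxy-4-(methoxymethoxy)-3-(3-methylbut-2-en-1-yl)phenyl]-2-[2-methoxy-4-(methoxymethoxy)phenyl]-3-oxoprop-1-en-1-olate | [Na+].[O-]/C=C(/c1ccc(OCOC)cc1OC)C(=O)c1c(OC)c(CC=C(C)C)c(OCOC)cc1F | intermediate (not isolated)
13 | 5-methoxy-3-[2-methoxy-4-(methoxymethoxy)phenyl]-7-(methoxymethoxy)-6-(3-methylbut-2-en-1-yl)-4H-chromen-4-one | COCOc1ccc(-c2coc3cc(OCOC)c(CC=C(C)C)c(OC)c3c2=O)c(OC)c1 | intermediate
14 | rac-5-methoxy-3-[2-methoxy-4-(methoxymethoxy)phenyl]-7-(methoxymethoxy)-6-(3-methylbut-2-en-1-yl)-2,3-dihydro-4H-chromen-4-one | COCOc1ccc(C2COc3cc(OCOC)c(CC=C(C)C)c(OC)c3C2=O)c(OC)c1 | intermediate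
15 | rac-7-hydroxy-3-(4-hydroxy-2-methoxyphenyl)-5-methoxy-6-(3-methylbut-2-en-1-yl)-2,3-dihydro-4H-chromen-4-one | COc1cc(O)ccc1C1COc2cc(O)c(CC=C(C)C)c(OC)c2C1=O | intermediate
16 | (3R,4R)-3-(4-hydroxy-2-methoxyphenyl)-5-methoxy-6-(3-methylbut-2-en-1-yl)-3,4-dihydro-2H-chromene-4,7-diol | COc1cc(O)ccc1[C@@H]1COc2cc(O)c(CC=C(C)C)c(OC)c2[C@@H]1O | intermediate (not isolated)
17 | (3R)-3-(4-hydroxy-2-methoxyphenyl)-5-methoxy-6-(3-methylbut-2-en-1-yl)-2,3-dihydro-7H-chromen-7-one | COc1cc(O)ccc1[C@@H]1COC2=CC(=O)C(CC=C(C)C)=C(OC)C2=C1 | intermediate (not isolated)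
18 | (3R)-3-(4-hydroxy-2-methoxyphenyl)-5-methoxy-6-(3-methylbut-2-en-1-yl)-3,4-dihydro-2H-chromen-7-ol | COc1cc(O)ccc1[C@@H]1COc2cc(O)c(CC=C(C)C)c(OC)c2C1 | target

**Step count**
Total: 11 steps. Longest linear sequence: 10 steps (steps 1–5 and 7–11); step 6 is a one-step side branch.

**Steps most likely to fail**

Step 8. The chelated formyl enolate oxygen is a weak nucleophile and ring A is electron-rich. Fluoride displacement may therefore be slower than retro-Claisen loss of the formyl group or attack of residual ethoxide at C8a. The fallback gives up the one-pot closure and sets out from 10. The fluoride is first exchanged for hydroxide (KOH, DMSO–H2O, 80 °C) to give the 2-hydroxydeoxybenzoin 1-[6-hydroxy-2-methoxy-4-(methoxymethoxy)-3-(3-methylbut-2-en-1-yl)phenyl]-2-[2-methoxy-4-(methoxymethoxy)phenyl]ethan-1-one F1. Heating F1 with N,N-dimethylformamide dimethyl acetal should give the enaminone 3-(dimethylamino)-1-[6-hydroxy-2-methoxy-4-(methoxymethoxy)-3-(3-methylbut-2-en-1-yl)phenyl]-2-[2-methoxy-4-(methoxymethoxy)phenyl]prop-2-en-1-one F2. F2 closes by attack of the phenol oxygen at C2 with loss of dimethylamine, and the route is rejoined at isoflavone 13.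

Step 11. The benzylic alcohol may fail to ionise under the transfer-hydrogenation conditions, or the quinone methide may tautomerise to the achiral isoflav-3-ene and erode the enantiomeric purity. The fallback separates reduction from deoxygenation and sets out from the protected ketone 14. The same ruthenium catalyst and HCO2H/Et3N should give, with dynamic kinetic resolution, (3R,4R)-5-methoxy-3-[2-methoxy-4-(methoxymethoxy)phenyl]-7-(methoxymethoxy)-6-(3-methylbut-2-en-1-yl)-3,4-dihydro-2H-chromen-4-ol F3. 1,1'-Thiocarbonyldiimidazole converts it into O-[(3R,4R)-5-methoxy-3-[2-methoxy-4-(methoxymethoxy)phenyl]-7-(methoxymethoxy)-6-(3-methylbut-2-en-1-yl)-3,4-dihydro-2H-chromen-4-yl] 1H-imidazole-1-carbothioate F4. Barton–McCombie reduction (Bu3SnH, AIBN, toluene, 90 °C) removes the C4 oxygen through a benzylic radical that cannot affect C3 and gives (3R)-5-methoxy-3-[2-methoxy-4-(methoxymethoxy)phenyl]-7-(methoxymethoxy)-6-(3-methylbut-2-en-1-yl)-3,4-dihydro-2H-chromene F5. Mild acid (HCl, MeOH) then removes the MOM groups, and the route is rejoined at the target 18.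

Step 3. The [3,3] shift may go in part to the ring carbon next to fluorine (poor regioselectivity), or the tertiary ether may isomerise before it rearranges. The fallback moves the migrating group to the other oxygen, so that only one ortho carbon is free, and sets out from 2. Selective MOM protection of the non-chelated 4-OH (MOMCl, K2CO3) gives 1-[2-fluoro-6-hydroxy-4-(methoxymethoxy)phenyl]ethan-1-one F6. Palladium-catalysed etherification of the remaining OH with carbonate 3 gives 1-[2-fluoro-4-(methoxymethoxy)-6-(2-methylbut-3-en-2-yloxy)phenyl]ethan-1-one F7. Its Claisen rearrangement can only deliver the prenyl group to the carbon between the two oxygens, and the route is rejoined at 6.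

**Further compounds**
F1 | step 8 | 1-[6-hydroxy-2-methoxy-4-(methoxymethoxy)-3-(3-methylbut-2-en-1-yl)phenyl]-2-[2-methoxy-4-(methoxymethoxy)phenyl]ethan-1-one | COCOc1ccc(CC(=O)c2c(OC)c(CC=C(C)C)c(OCOC)cc2O)c(OC)c1
F2 | step 8 | 3-(dimethylamino)-1-[6-hydroxy-2-methoxy-4-(methoxymethoxy)-3-(3-methylbut-2-en-1-yl)phenyl]-2-[2-methoxy-4-(methoxymethoxy)phenyl]prop-2-en-1-one | COCOc1ccc(C(=CN(C)C)C(=O)c2c(OC)c(CC=C(C)C)c(OCOC)cc2O)c(OC)c1
F3 | step 11 | (3R,4R)-5-methoxy-3-[2-methoxy-4-(methoxymethoxy)phenyl]-7-(methoxymethoxy)-6-(3-methylbut-2-en-1-yl)-3,4-dihydro-2H-chromen-4-ol | COCOc1ccc([C@@H]2COc3cc(OCOC)c(CC=C(C)C)c(OC)c3[C@@H]2O)c(OC)c1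
F4 | step 11 | O-[(3R,4R)-5-methoxy-3-[2-methoxy-4-(methoxymethoxy)phenyl]-7-(methoxymethoxy)-6-(3-methylbut-2-en-1-yl)-3,4-dihydro-2H-chromen-4-yl] 1H-imidazole-1-carbothioate | COCOc1ccc([C@@H]2COc3cc(OCOC)c(CC=C(C)C)c(OC)c3[C@@H]2OC(=S)n4ccnc4)c(OC)c1
F5 | step 11 | (3R)-5-methoxy-3-[2-methoxy-4-(methoxymethoxy)phenyl]-7-(methoxymethoxy)-6-(3-methylbut-2-en-1-yl)-3,4-dihydro-2H-chromene | COCOc1ccc([C@@H]2COc3cc(OCOC)c(CC=C(C)C)c(OC)c3C2)c(OC)c1
F6 | step 3 | 1-[2-fluoro-6-hydroxy-4-(methoxymethoxy)phenyl]ethan-1-one | CC(=O)c1c(O)cc(OCOC)cc1F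
F7 | step 3 | 1-[2-fluoro-4-(methoxymethoxy)-6-(2-methylbut-3-en-2-yloxy)phenyl]ethan-1-one | CC(=O)c1c(OC(C)(C)C=C)cc(OCOC)cc1F
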